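**Retrosynthetic overview**

1. The target is ent-epifisetinidol-(4α→6)-ent-epifisetinidol, two identical (2S,3S)-2,3-cis flavan-3-ol units. The last disconnections are global O-debenzylation and the C4–C6′ interflavan bond (Friedel–Crafts capture of a C4 cation by C6 of a second monomer, anti to O3).
2. Both halves therefore come from one monomer. Its ring C is disconnected at the aryl ether bond O1–C8a, so the C2–O bond is never broken and an open-chain syn-1,2-diol monoether maps directly onto the 2,3-cis series.
3. Enabling feature: in ring A the 7-OH is para to C4a and O1 sits on C8a (ortho to C4a, meta to C7), so ring A is a latent para-alkylphenol. In its para-quinol (4-alkyl-4-hydroxycyclohexa-2,5-dienone) C8a is an enone β-carbon; oxa-Michael addition of the C2 hydroxyl, then loss of the C4a hydroxyl as water, restores ring A with both oxygens in place.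
4. The para-alkylphenol precursor is L-tyrosine plus ring B: phenol ring = ring A, CH2 = C4, α-carbon = C3 (retentive diazotisation), carboxyl carbon = C2 (chelation-controlled aryl Grignard addition).
5. Ring order: ring A (from tyrosine, dearomatised then re-aromatised) → ring C (key step, serving both units) → C4 activation through the ring A quinone methide → interflavan bond → deprotection.

Key step: step 9

Remark: the two 4-methoxy intermediates are drawn as their 3,4-trans epimers and the transient Michael adduct of the key step as one of its two cis-fused epimers; these centres are erased later, so epimer mixtures serve equally.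

**Route**

Step 1
Reactants: 1 L-tyrosine
Product: 2 (S)-2-hydroxy-3-(4-hydroxyphenyl)propanoic acid
Conditions: NaNO2, 1 M H2SO4 (aq), 0 °C → rt
Reagents that add atoms: water, O
Why: Diazotisation of the α-amino acid (hydroxy-de-amination) should proceed with net retention by double inversion through the α-lactone, so the (S) centre of tyrosine becomes the (S) carbinol that will be C3.

Step 2
Reactants: 2 (S)-2-hydroxy-3-(4-hydroxyphenyl)propanoic acid
Product: 3 methyl (S)-2-hydroxy-3-(4-hydroxyphenyl)propanoate
Conditions: MeOH, H2SO4 (cat.), reflux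
Reagents that add atoms: methanol, CO
Why: Fischer esterification, which does not touch the stereocentre.

Step 3
Reactants: 3 methyl (S)-2-hydroxy-3-(4-hydroxyphenyl)propanoate
Product: 4 methyl (S)-2-hydroxy-3-[4-(triisopropylsilyloxy)phenyl]propanoate
Conditions: i-Pr3SiCl (1.05 equiv), imidazole, DMF, 0 °C
Reagents that add atoms: chlorotriisopropylsilane, CC(C)[Si](Cl)(C(C)C)C(C)C
Why: Silylation with the bulky chlorosilane should be selective for the phenol over the hindered secondary α-hydroxy ester.

Step 4
Reactants: 4 methyl (S)-2-hydroxy-3-[4-(triisopropylsilyloxy)phenyl]propanoate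
Product: 5 methyl (S)-2-(benzyloxy)-3-[4-(triisopropylsilyloxy)phenyl]propanoate
Conditions: BnBr, Ag2O, 4 Å MS, CH2Cl2, rt, dark
Reagents that add atoms: benzyl bromide, BrCc1ccccc1
Why: Ag2O-promoted Williamson-type benzylation runs without a strong base, so the α-centre should not enolise or racemise.

Step 5
Reactants: 5 methyl (S)-2-(benzyloxy)-3-[4-(triisopropylsilyloxy)phenyl]propanoate
Product: 6 (S)-2-(benzyloxy)-3-[4-(triisopropylsilyloxy)phenyl]propanal
Conditions: i-Bu2AlH (1.1 equiv), CH2Cl2, −78 °C; aq. potassium sodium tartrate (KNaC4H4O6); used crude at once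
Reagents that add atoms: none
Why: Low-temperature hydride reduction of the ester stops at the aluminium hemiacetal, which releases the aldehyde on work-up; immediate use avoids α-epimerisation.

Step 6
Reactants: 6 (S)-2-(benzyloxy)-3-[4-(triisopropylsilyloxy)phenyl]propanal; 7 4-bromo-1,2-bis(benzyloxy)benzene
Product: 9 (1S,2S)-2-(benzyloxy)-1-[3,4-bis(benzyloxy)phenyl]-3-[4-(triisopropylsilyloxy)phenyl]propan-1-ol, via aryl Grignard reagent 8 (not isolated)
Conditions: 7, Mg, THF, rt; then added to 6 and MgBr2·OEt2 in CH2Cl2, −78 °C; H2O/aq. NH4Cl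
Reagents that add atoms: none
Why: Cram-chelate-controlled Grignard addition: magnesium bridges the carbonyl and α-benzyloxy oxygens and the aryl group attacks from the face of the α-hydrogen, which should set the new carbinol centre (future C2) syn to the benzyloxy centre, i.e. (1S,2S).

Step 7
Reactants: 9 (1S,2S)-2-(benzyloxy)-1-[3,4-bis(benzyloxy)phenyl]-3-[4-(triisopropylsilyloxy)phenyl]propan-1-ol
Product: 10 (1S,2S)-2-(benzyloxy)-1-[3,4-bis(benzyloxy)phenyl]-3-(4-hydroxyphenyl)propan-1-ol
Conditions: Bu4NF, AcOH, THF, 0 °C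
Reagents that add atoms: none
Why: Fluoride-induced cleavage of the aryl silyl ether; benzyl ethers and the benzylic alcohol are inert under buffered conditions.

Step 8
Reactants: 10 (1S,2S)-2-(benzyloxy)-1-[3,4-bis(benzyloxy)phenyl]-3-(4-hydroxyphenyl)propan-1-ol
Product: 12 4-[(2S,3S)-2-(benzyloxy)-3-[3,4-bis(benzyloxy)phenyl]-3-hydroxypropyl]-4-hydroxycyclohexa-2,5-dien-1-one, via para-peroxyquinol 11 (not isolated)
Conditions: Oxone (2KHSO5·KHSO4·K2SO4), NaHCO3, MeCN/H2O, rt; then aq. Na2S2O3
Reagents that add atoms: potassium peroxymonosulfate, [K+].[O-]S(=O)(=O)OO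
Why: Singlet-oxygen dearomatisation (para-hydroperoxidation) of a para-alkylphenol, followed by thiosulfate reduction of the hydroperoxide, should give the para-quinol; no phenoxonium cation is formed, so the free side-chain hydroxyl cannot spirocyclise, and the new quaternary carbon is not a stereocentre.

Step 9
Reactants: 12 4-[(2S,3S)-2-(benzyloxy)-3-[3,4-bis(benzyloxy)phenyl]-3-hydroxypropyl]-4-hydroxycyclohexa-2,5-dien-1-one
Product: 14 (2S,3S)-3-(benzyloxy)-2-[3,4-bis(benzyloxy)phenyl]chroman-7-ol, via cis-fused ketol 13 (not isolated)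
Conditions: DBU (0.2 equiv), CH2Cl2, 0 °C → rt; then TsOH·H2O (0.5 equiv), 4 Å MS, rt → 35 °C, one flask
Reagents that add atoms: none
Why: Proposed new method: DBU generates the alkoxide of the benzylic hydroxyl of 12 (future O1), which adds to a β-carbon of the cross-conjugated dienone (oxa-Michael addition) and so forms the O1–C8a bond and ring C in the cis-fused ketol 13; the sulfonic acid then enolises the remaining enone towards C8, ionises the tertiary allylic C4a–OH to a cyclohexadienyl (Wheland-type) cation and removes H8a, so that water is lost and ring A is aromatic again with O1 on C8a and the former carbonyl oxygen as 7-OH. The closest known reaction types are the oxa-Michael cyclisation of para-quinols that carry a hydroxyalkyl chain and the conjugate addition of external nucleophiles to para-quinols followed by loss of water to give 3-substituted 4-alkylphenols; their intramolecular union with an alcohol to build a chroman is the unproven part. Ring C closes in the 6-exo-trig mode, and ring A is not closed but re-aromatised. No lasting stereocentre is made: C2 and C3 are carried over from 10 untouched because the C2–O bond is never broken, and the two ring-fusion centres of 13 disappear on aromatisation. Three selectivities are needed: six- rather than five-membered ring closure (secured by the benzyl group on O3, which leaves only the benzylic hydroxyl free), attack at the carbon ortho to the side chain (secured because only the two constitutionally equivalent dienone β-carbons are electrophilic), and aromatisation rather than retro-Michael opening, dienone–phenol rearrangement or ionisation of the electron-rich benzylic C–O bond (secured by running the Michael step under base first, by sub-stoichiometric acid at or below 35 °C and by the driving force of aromatisation).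

Step 10
Reactants: 14 (2S,3S)-3-(benzyloxy)-2-[3,4-bis(benzyloxy)phenyl]chroman-7-ol
Product: 15 (2S,3S)-3,7-bis(benzyloxy)-2-[3,4-bis(benzyloxy)phenyl]chromane
Conditions: BnBr, K2CO3, DMF, rt
Reagents that add atoms: benzyl bromide, BrCc1ccccc1
Why: Williamson ether synthesis on the phenoxide; with the 4′-oxygen benzylated no base-induced C2 epimerisation through a ring B quinone methide is possible.

Step 11
Reactants: 14 (2S,3S)-3-(benzyloxy)-2-[3,4-bis(benzyloxy)phenyl]chroman-7-ol
Product: 17 (2S,3S,4R)-3-(benzyloxy)-2-[3,4-bis(benzyloxy)phenyl]-4-methoxychroman-7-ol, via para-quinone methide 16 (not isolated)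
Conditions: DDQ (2,3-dichloro-5,6-dicyano-1,4-benzoquinone, 1.0 equiv), MeOH/CH2Cl2, −20 → 0 °C
Reagents that add atoms: methanol, CO
Why: Quinone dehydrogenation of the para-alkylphenol should give the ring A quinone methide (C4=C4a), which adds methanol at C4 (1,6-addition) mainly anti to the C3 benzyloxy group; the C4 configuration is irrelevant because it is ionised in step 13.

Step 12
Reactants: 17 (2S,3S,4R)-3-(benzyloxy)-2-[3,4-bis(benzyloxy)phenyl]-4-methoxychroman-7-ol
Product: 18 (2S,3S,4R)-3,7-bis(benzyloxy)-2-[3,4-bis(benzyloxy)phenyl]-4-methoxychromane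
Conditions: BnBr, K2CO3, DMF, rt
Reagents that add atoms: benzyl bromide, BrCc1ccccc1
Why: Williamson ether synthesis; a mild base at room temperature should not expel methoxide from the para-hydroxybenzylic ether.

Step 13
Reactants: 18 (2S,3S,4R)-3,7-bis(benzyloxy)-2-[3,4-bis(benzyloxy)phenyl]-4-methoxychromane; 15 (2S,3S)-3,7-bis(benzyloxy)-2-[3,4-bis(benzyloxy)phenyl]chromane
Product: 19 (2S,3S,4S)-3,7-bis(benzyloxy)-4-[(2S,3S)-3,7-bis(benzyloxy)-2-[3,4-bis(benzyloxy)phenyl]chroman-6-yl]-2-[3,4-bis(benzyloxy)phenyl]chromane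
Conditions: TMSOTf (0.2 equiv), 15 (4 equiv, excess recovered), 4 Å MS, CH2Cl2, −78 → −40 °C; Et3N quench
Reagents that add atoms: none
Why: Lewis-acid ionisation of the 4-methoxy group gives the C4 benzylic cation (stabilised by O1 and the 7-benzyloxy group), which is captured in a Friedel–Crafts reaction by C6 of 15 (para to O1, ortho to the benzyloxy group, unhindered, whereas C8 is flanked by two oxygens) from the face anti to the C3 benzyloxy group of the 2,3-cis unit, which should set C4 as 3,4-trans.

Step 14
Reactants: 19 (2S,3S,4S)-3,7-bis(benzyloxy)-4-[(2S,3S)-3,7-bis(benzyloxy)-2-[3,4-bis(benzyloxy)phenyl]chroman-6-yl]-2-[3,4-bis(benzyloxy)phenyl]chromane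
Product: 20 (2S,3S,4R)-2-(3,4-dihydroxyphenyl)-4-[(2S,3S)-2-(3,4-dihydroxyphenyl)-3,7-dihydroxychroman-6-yl]chromane-3,7-diol
Conditions: H2 (1 atm), Pd(OH)2/C, THF/MeOH/H2O, rt
Reagents that add atoms: none
Why: Catalytic hydrogenolysis of the eight benzyl ethers; the interflavan bond and the two C2–O1 bonds are expected to survive these standard conditions, and the C4 descriptor changes from S to R only through the priority rules.

**Compound list**

1 | L-tyrosine | N[C@@H](Cc1ccc(O)cc1)C(=O)O | starting material
2 | (S)-2-hydroxy-3-(4-hydroxyphenyl)propanoic acid | O[C@@H](Cc1ccc(O)cc1)C(=O)O | intermediate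
3 | methyl (S)-2-hydroxy-3-(4-hydroxyphenyl)propanoate | O[C@@H](Cc1ccc(O)cc1)C(=O)OC | intermediate
4 | methyl (S)-2-hydroxy-3-[4-(triisopropylsilyloxy)phenyl]propanoate | O[C@@H](Cc1ccc(O[Si](C(C)C)(C(C)C)C(C)C)cc1)C(=O)OC | intermediate
5 | methyl (S)-2-(benzyloxy)-3-[4-(triisopropylsilyloxy)phenyl]propanoate | C(c1ccccc1)O[C@@H](Cc1ccc(O[Si](C(C)C)(C(C)C)C(C)C)cc1)C(=O)OC | intermediate
6 | (S)-2-(benzyloxy)-3-[4-(triisopropylsilyloxy)phenyl]propanal | C(c1ccccc1)O[C@@H](Cc1ccc(O[Si](C(C)C)(C(C)C)C(C)C)cc1)C=O | intermediate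
7 | 4-bromo-1,2-bis(benzyloxy)benzene | Brc1ccc(OCc2ccccc2)c(OCc2ccccc2)c1 | starting material
8 | [3,4-bis(benzyloxy)phenyl]magnesium bromide | Br[Mg]c1ccc(OCc2ccccc2)c(OCc2ccccc2)c1 | intermediate (not isolated)
9 | (1S,2S)-2-(benzyloxy)-1-[3,4-bis(benzyloxy)phenyl]-3-[4-(triisopropylsilyloxy)phenyl]propan-1-ol (syn) | O[C@@H](c1ccc(OCc2ccccc2)c(OCc2ccccc2)c1)[C@@H](OCc1ccccc1)Cc1ccc(O[Si](C(C)C)(C(C)C)C(C)C)cc1 | intermediate
10 | (1S,2S)-2-(benzyloxy)-1-[3,4-bis(benzyloxy)phenyl]-3-(4-hydroxyphenyl)propan-1-ol | O[C@@H](c1ccc(OCc2ccccc2)c(OCc2ccccc2)c1)[C@@H](OCc1ccccc1)Cc1ccc(O)cc1 | intermediate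
11 | 4-[(2S,3S)-2-(benzyloxy)-3-[3,4-bis(benzyloxy)phenyl]-3-hydroxypropyl]-4-hydroperoxycyclohexa-2,5-dien-1-one | O[C@@H](c1ccc(OCc2ccccc2)c(OCc2ccccc2)c1)[C@@H](OCc1ccccc1)CC1(OO)C=CC(=O)C=C1 | intermediate (not isolated)
12 | 4-[(2S,3S)-2-(benzyloxy)-3-[3,4-bis(benzyloxy)phenyl]-3-hydroxypropyl]-4-hydroxycyclohexa-2,5-dien-1-one | O[C@@H](c1ccc(OCc2ccccc2)c(OCc2ccccc2)c1)[C@@H](OCc1ccccc1)CC1(O)C=CC(=O)C=C1 | intermediate
13 | (2S,3S,4aS,8aS)-3-(benzyloxy)-2-[3,4-bis(benzyloxy)phenyl]-4a-hydroxy-2,3,4,4a,8,8a-hexahydro-7H-chromen-7-one (cis-fused; drawn with 4a-OH and 8a-H on the face of the 2-aryl group, the other cis-fused epimer converges) | O=C1C[C@@H]2O[C@@H](c3ccc(OCc4ccccc4)c(OCc4ccccc4)c3)[C@@H](OCc3ccccc3)C[C@]2(O)C=C1 | intermediate (not isolated)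
14 | (2S,3S)-3-(benzyloxy)-2-[3,4-bis(benzyloxy)phenyl]chroman-7-ol (3,3′,4′-tri-O-benzyl-ent-epifisetinidol) | Oc1ccc2c(c1)O[C@@H](c1ccc(OCc3ccccc3)c(OCc3ccccc3)c1)[C@@H](OCc1ccccc1)C2 | intermediate
15 | (2S,3S)-3,7-bis(benzyloxy)-2-[3,4-bis(benzyloxy)phenyl]chromane | C(c1ccccc1)Oc1ccc2c(c1)O[C@@H](c1ccc(OCc3ccccc3)c(OCc3ccccc3)c1)[C@@H](OCc1ccccc1)C2 | intermediate
16 | (2S,3S)-3-(benzyloxy)-2-[3,4-bis(benzyloxy)phenyl]-2,3-dihydro-7H-chromen-7-one (ring A para-quinone methide) | O=C1C=CC2=C[C@H](OCc3ccccc3)[C@H](c3ccc(OCc4ccccc4)c(OCc4ccccc4)c3)OC2=C1 | intermediate (not isolated)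
17 | (2S,3S,4R)-3-(benzyloxy)-2-[3,4-bis(benzyloxy)phenyl]-4-methoxychroman-7-ol | Oc1ccc2c(c1)O[C@@H](c1ccc(OCc3ccccc3)c(OCc3ccccc3)c1)[C@@H](OCc1ccccc1)[C@@H]2OC | intermediate
18 | (2S,3S,4R)-3,7-bis(benzyloxy)-2-[3,4-bis(benzyloxy)phenyl]-4-methoxychromane | C(c1ccccc1)Oc1ccc2c(c1)O[C@@H](c1ccc(OCc3ccccc3)c(OCc3ccccc3)c1)[C@@H](OCc1ccccc1)[C@@H]2OC | intermediate
19 | (2S,3S,4S)-3,7-bis(benzyloxy)-4-[(2S,3S)-3,7-bis(benzyloxy)-2-[3,4-bis(benzyloxy)phenyl]chroman-6-yl]-2-[3,4-bis(benzyloxy)phenyl]chromane (octa-O-benzyl dimer, upper unit 2,3-cis-3,4-trans) | C(c1ccccc1)Oc1ccc2c(c1)O[C@@H](c1ccc(OCc3ccccc3)c(OCc3ccccc3)c1)[C@@H](OCc1ccccc1)[C@@H]2c1cc2c(cc1OCc1ccccc1)O[C@@H](c1ccc(OCc3ccccc3)c(OCc3ccccc3)c1)[C@@H](OCc1ccccc1)C2 | intermediate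
20 | (2S,3S,4R)-2-(3,4-dihydroxyphenyl)-4-[(2S,3S)-2-(3,4-dihydroxyphenyl)-3,7-dihydroxychroman-6-yl]chromane-3,7-diol (ent-epifisetinidol-(4α→6)-ent-epifisetinidol) | Oc1ccc2c(c1)O[C@@H](c1ccc(O)c(O)c1)[C@@H](O)[C@@H]2c1cc2c(cc1O)O[C@@H](c1ccc(O)c(O)c1)[C@@H](O)C2 | target

**Step count and risks**

Total number of steps: 14. Longest linear sequence: 13 steps (steps 1–9 and 11–14; step 10 is a one-step branch that turns part of 14 into the nucleophile 15).

Step 9 (proposed new method). After the Michael closure, the acid stage may reopen ring C (retro-Michael), may trigger a 1,2-shift of the side chain in re-formed 12 (dienone–phenol rearrangement), or may ionise the benzylic C2–O bond and epimerise C2 faster than water is lost. The fallback uses known chemistry, sets out from 12 and comes back at 14. The cyclisation is run under base alone (catalytic DBU or K2CO3, the known oxa-Michael closure of para-quinols) and the ketol 13 is isolated. It is then dehydrated with the Burgess reagent (methyl N-(triethylammoniosulfonyl)carbamate) in THF at 50 °C. The 4a-OH and H8a of the cis-fused ketol are syn, so the concerted syn-elimination is geometrically allowed; the resulting cyclohexadienone (or its C4=C4a isomer) tautomerises to the phenol 14 on work-up without any acid. This fallback makes no new compound.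

Step 11. The first-formed 4-methoxy phenol may be dehydrogenated a second time at C4 (over-oxidation to the ketal or 4-ketone), the quinone methide 16 may tautomerise to the flav-3-ene, or 16 may be captured by unreacted 14. The fallback sets out from 14 (with 15 as partner) and comes back at 20. DDQ (1 equiv) is added at −40 °C to 14 and 15 (4 equiv) in CH2Cl2 without any alcohol, so that 16 is formed in the presence of its final trap. Catalytic BF3·OEt2 then promotes the 1,6-arylation (quinone-methide Friedel–Crafts reaction) through C6 of 15. This should give the hepta-O-benzyl dimer with a free 7-hydroxyl on the upper unit F1, which has no oxidisable C4–O ether stage. Hydrogenolysis of F1 under the conditions of step 14 gives 20.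

Step 13. The cation from 18 may be captured by a second molecule of 18 or by the product 19 (oligomerisation), and some attack through C8 of 15 may occur. The fallback sets out from 18 and comes back at 20. Bromination of 18 with N-bromosuccinimide (1 equiv, CH2Cl2, −20 °C) at C6, the most activated and unhindered ring A position, should give the 6-bromo-4-methoxy ether F2, whose own nucleophilic site is blocked. F2 is then coupled with only a slight excess of 15 (TMSOTf, CH2Cl2, −78 °C) to the 6-bromo octa-O-benzyl dimer F3. Hydrogenolysis over Pd(OH)2/C with H2 and Et3N removes the bromine together with the benzyl groups and gives 20.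

**Further compounds**

F0 | step 9 | none | none
F1 | step 11 | hepta-O-benzyl dimer with free 7-hydroxyl on the upper unit (7-O-debenzyl analogue of 19) | Oc1ccc2c(c1)O[C@@H](c1ccc(OCc3ccccc3)c(OCc3ccccc3)c1)[C@@H](OCc1ccccc1)[C@@H]2c1cc2c(cc1OCc1ccccc1)O[C@@H](c1ccc(OCc3ccccc3)c(OCc3ccccc3)c1)[C@@H](OCc1ccccc1)C2
F2 | step 13 | 6-bromo derivative of 18 (3,7-bis(benzyloxy)-2-[3,4-bis(benzyloxy)phenyl]-6-bromo-4-methoxychromane, 2,3-cis-3,4-trans) | C(c1ccccc1)Oc1c(Br)cc2c(c1)O[C@@H](c1ccc(OCc3ccccc3)c(OCc3ccccc3)c1)[C@@H](OCc1ccccc1)[C@@H]2OC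
F3 | step 13 | 6-bromo derivative of 19 (bromine on C6 of the upper unit) | C(c1ccccc1)Oc1c(Br)cc2c(c1)O[C@@H](c1ccc(OCc3ccccc3)c(OCc3ccccc3)c1)[C@@H](OCc1ccccc1)[C@@H]2c1cc2c(cc1OCc1ccccc1)O[C@@H](c1ccc(OCc3ccccc3)c(OCc3ccccc3)c1)[C@@H](OCc1ccccc1)C2
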